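**Retrosynthetic overview**

1. Sarothralin is cut last at the CH2 bridge: isobutyrylfilicinic acid adds to an ortho-quinone methide released from a phenolic Mannich base of the 2-O-prenyl phlorobenzophenone half, whose para-hydroxyl stays a triisopropylsilyl ether until the final step.
2. Isobutyrylfilicinic acid comes by hydrolysis from its masked form, which is cut into 3-ethoxy-4,4-dimethylcyclobutenone and a methoxyalkyne carrying the isobutyryl group as a silyl enol ether. A thermal cascade (4π opening, [2+2], 4π opening, 6π closure) inserts the two alkyne carbons between the ring C=O and the former C2 of the four-membered ring.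
3. Enabling feature: in the acylfilicinic ring the C1 carbonyl is flanked by the quaternary C6(CH3)2 carbon and oxygen sits on alternate carbons (C1, C3, C5). The ring is therefore a non-aromatizable 6,6-dimethylcyclohexa-2,4-dienone, the product expected from 6π closure of a dienylketene with a dimethyl terminus. C6–C1 maps onto dimethylketene, C4–C5 and C2–C3 onto two alkoxyalkynes.
4. Ring order: the cyclobutenone ring first (ketene plus ethoxyacetylene), then the six-membered ring from it. Both benzene rings are bought in 2,4,6-trihydroxybenzophenone (para-silylation, mono-O-prenylation, Mannich reaction).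

Key step: step 4

Remark: the β-triketone ring is written throughout in the enol form of the target SMILES (it equilibrates with its other enol forms), and the target has no stereocentre.
Remark: compounds 1, 2, 5, 6 and 18 and all reagents are taken as purchasable (1 as a hexanes solution).

**Route**

Step 1
Reactants: 1 ethoxyethyne; 2 2-methylpropanoyl chloride
Product: 4 3-ethoxy-4,4-dimethylcyclobut-2-en-1-one, via dimethylketene 3 (not isolated)
Conditions: Et3N, MeCN, rt → 50 °C
Reagents that add atoms: none
Why: Dehydrochlorination of 2 gives dimethylketene, which should undergo the ketene–alkoxyalkyne [2+2] cycloaddition with the nucleophilic terminal alkyne carbon bonding to the ketene carbonyl carbon, placing OEt at C3 and the C(CH3)2 group at C4.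

Step 2
Reactants: 5 2-chloro-1,1-dimethoxyethane; 6 N-methoxy-N,2-dimethylpropanamide
Product: 11 1-methoxy-4-methylpent-1-yn-3-one, via 1-chloro-2-methoxyethene 7 (not isolated), via methoxyethyne 8 (not isolated), via lithium methoxyethynide 9 (not isolated), via lithium hemiaminal alkoxide 10 (not isolated)
Conditions: LiN(iPr)2 (3 equiv), THF, −78 → 0 °C; then 6, −78 → −20 °C; cold aq. NH4Cl
Reagents that add atoms: none
Why: Two base-induced eliminations and a deprotonation convert the chloroacetal into the lithium alkoxyacetylide, and the Weinreb ketone synthesis should stop at the ynone because the chelated adduct 10 survives until the buffered quench.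

Step 3
Reactants: 11 1-methoxy-4-methylpent-1-yn-3-one
Product: 12 tert-butyl[(1-methoxy-4-methylpent-3-en-1-yn-3-yl)oxy]dimethylsilane
Conditions: TBSOTf, iPr2NEt, Et2O, −78 → 0 °C
Reagents that add atoms: tert-butyldimethylsilyl trifluoromethanesulfonate, CC(C)(C)[Si](C)(C)OS(=O)(=O)C(F)(F)F
Why: Soft enolization (silyl triflate with a hindered tertiary amine) should give the silyl enol ether at the only α-hydrogen, the isopropyl methine, which has no E/Z issue, masks the acyl group and turns the push–pull ynone into an electron-rich ynol ether.

Step 4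
Reactants: 4 3-ethoxy-4,4-dimethylcyclobut-2-en-1-one; 12 tert-butyl[(1-methoxy-4-methylpent-3-en-1-yn-3-yl)oxy]dimethylsilane
Product: 16 2-(1-silyloxy-2-methylprop-1-enyl)-5-ethoxy-3-methoxy-6,6-dimethylcyclohexa-2,4-dien-1-one, via vinylketene 13 (not isolated), via alkenylcyclobutenone 14 (not isolated), via dienylketene 15 (not isolated)
Conditions: 12 (1.3 equiv), toluene, 130 °C, sealed tube, argon
Reagents that add atoms: none
Why: Proposed new method: heating opens cyclobutenone 4 by conrotatory 4π-electrocyclic cleavage of its C1–C4 bond to vinylketene 13, whose electrophilic ketene carbon is attacked by the oxygen-remote alkyne carbon of 12 in a regiospecific [2+2] cycloaddition (four-membered ring closure) that gives 14. A second 4π opening of 14 gives dienylketene 15, and thermal disrotatory 6π-electrocyclization onto its dimethyl-substituted terminus closes the six-membered ring as dienone 16, so that net the two alkyne carbons are inserted between the carbonyl carbon and the former C2 of 4 (new ring bonds C1–C2 and C3–C4 of 16; the C1–C6 bond is broken and re-formed). The closest known reaction type is the Danheiser benzannulation of cyclobutenones with alkoxy- or siloxyalkynes; the extension lies in using a 3-alkoxy-4,4-dimethylcyclobutenone, whose quaternary carbon stops the cascade at a 2,4-cyclohexadienone instead of a phenol, a closure known from the thermal return of dienylketenes to 6,6-disubstituted cyclohexa-2,4-dienones. No stereocentre remains in 16, the one in 14 being transient and racemic. The step needs regioselectivity in the [2+2] event, secured by the methoxy group, which makes the remote alkyne carbon the nucleophile and stabilizes positive charge on the carbon that bonds to the ketene α-carbon, and chemoselectivity for the triple bond over the tetrasubstituted silyl enol ether, secured by its steric shielding. Masking the acyl group as a silyl enol ether keeps the alkyne electron-rich, the methyl (not ethyl) ynol ether cannot fragment by retro-ene loss of an alkene at this temperature, and the reversibility of both ring openings funnels whichever ketene geometry forms first into the closable one.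

Step 5
Reactants: 16 2-(1-silyloxy-2-methylprop-1-enyl)-5-ethoxy-3-methoxy-6,6-dimethylcyclohexa-2,4-dien-1-one
Product: 17 isobutyrylfilicinic acid
Conditions: 2 M aq. HCl, THF, 60 °C
Reagents that add atoms: water, O
Why: Acid hydrolysis of the silyl enol ether and of the two vinylogous-ester enol ethers should release the isobutyryl ketone and both ring oxygens, the product settling as the stable hydrogen-bonded enol form of the β-triketone, which can be purified by extraction as an acid.

Step 6
Reactants: 18 2,4,6-trihydroxybenzophenone
Product: 19 2,6-dihydroxy-4-(triisopropylsilyloxy)benzophenone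
Conditions: TIPSCl (1.05 equiv), imidazole, DMF, 0 °C
Reagents that add atoms: chlorotri(propan-2-yl)silane, CC(C)[Si](Cl)(C(C)C)C(C)C
Why: Selective silylation should occur at the para hydroxyl, the most acidic and the only one neither hydrogen-bonded to nor shielded by the benzoyl group, which the bulky silyl chloride discriminates further.

Step 7
Reactants: 19 2,6-dihydroxy-4-(triisopropylsilyloxy)benzophenone
Product: 20 2-hydroxy-6-(prenyloxy)-4-(triisopropylsilyloxy)benzophenone
Conditions: 3-methylbut-2-en-1-ol, PPh3, DIAD, THF, 0 °C → rt
Reagents that add atoms: 3-methylbut-2-en-1-ol, CC(C)=CCO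
Why: Mitsunobu etherification alkylates one of the two equivalent ortho hydroxyls on oxygen under neutral conditions that spare the aryl silyl ether, and it should stop at the mono-ether because the remaining hydroxyl is then locked in a strong hydrogen bond to the ketone.

Step 8
Reactants: 20 2-hydroxy-6-(prenyloxy)-4-(triisopropylsilyloxy)benzophenone
Product: 21 3-[(dimethylamino)methyl]-2-hydroxy-6-(prenyloxy)-4-(triisopropylsilyloxy)benzophenone
Conditions: CH2=NMe2+ I−, Et3N, CH2Cl2, rt
Reagents that add atoms: N,N-dimethylmethyleneiminium iodide, C=[N+](C)C.[I-]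
Why: Phenolic Mannich aminomethylation with the preformed iminium salt should go ortho to the only free hydroxyl, since the other open ring carbon has no neighbouring hydroxyl and lies between two ether groups.

Step 9
Reactants: 17 isobutyrylfilicinic acid; 21 3-[(dimethylamino)methyl]-2-hydroxy-6-(prenyloxy)-4-(triisopropylsilyloxy)benzophenone
Product: 23 sarothralin mono(triisopropylsilyl) ether, via ortho-quinone methide 22 (not isolated)
Conditions: 1,4-dioxane, 90 °C; dilute citric acid work-up
Reagents that add atoms: none
Why: Proton transfer from the acidic triketone to the benzylic amine and thermal loss of dimethylamine give the ortho-quinone methide, and Michael addition of the only ring CH carbon of 17 should form the methylene bridge, the established mode of joining the halves of methylene-bridged acylphloroglucinols.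

Step 10
Reactants: 23 sarothralin mono(triisopropylsilyl) ether
Product: 24 sarothralin
Conditions: Bu4NF, AcOH, THF, 0 °C
Reagents that add atoms: none
Why: Fluoride-mediated cleavage of the aryl silyl ether, buffered with acetic acid, should free the last phenol without touching the prenyl ether, the benzophenone or the enolized triketone.

**Compound list**

1 | ethoxyethyne (ethoxyacetylene) | CCOC#C | starting material
2 | 2-methylpropanoyl chloride (isobutyryl chloride) | CC(C)C(=O)Cl | starting material
3 | 2-methylprop-1-en-1-one (dimethylketene) | CC(C)=C=O | intermediate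
4 | 3-ethoxy-4,4-dimethylcyclobut-2-en-1-one | CCOC1=CC(=O)C1(C)C | intermediate
5 | 2-chloro-1,1-dimethoxyethane | COC(CCl)OC | starting material
6 | N-methoxy-N,2-dimethylpropanamide | CC(C)C(=O)N(C)OC | starting material
7 | 1-chloro-2-methoxyethene (E/Z mixture) | COC=CCl | intermediate
8 | methoxyethyne | COC#C | intermediate
9 | lithium methoxyethynide | COC#[C-].[Li+] | intermediate
10 | lithium 1-methoxy-3-[methoxy(methyl)amino]-4-methylpent-1-yn-3-olate (racemic) | COC#CC([O-])(C(C)C)N(C)OC.[Li+] | intermediate
11 | 1-methoxy-4-methylpent-1-yn-3-one | COC#CC(=O)C(C)C | intermediate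
12 | tert-butyl[(1-methoxy-4-methylpent-3-en-1-yn-3-yl)oxy]dimethylsilane | COC#CC(O[Si](C)(C)C(C)(C)C)=C(C)C | intermediate
13 | 3-ethoxy-4-methylpenta-1,3-dien-1-one | O=C=CC(OCC)=C(C)C | intermediate
14 | 2-{1-[tert-butyl(dimethyl)silyl]oxy-2-methylprop-1-en-1-yl}-4-(1-ethoxy-2-methylprop-1-en-1-yl)-3-methoxycyclobut-2-en-1-one (racemic) | O=C1C(C(O[Si](C)(C)C(C)(C)C)=C(C)C)=C(OC)C1C(OCC)=C(C)C | intermediate
15 | (3E)-2-{1-[tert-butyl(dimethyl)silyl]oxy-2-methylprop-1-en-1-yl}-5-ethoxy-3-methoxy-6-methylhepta-1,3,5-trien-1-one | O=C=C(C(O[Si](C)(C)C(C)(C)C)=C(C)C)/C(OC)=C\C(OCC)=C(C)C | intermediate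
16 | 2-{1-[tert-butyl(dimethyl)silyl]oxy-2-methylprop-1-en-1-yl}-5-ethoxy-3-methoxy-6,6-dimethylcyclohexa-2,4-dien-1-one | O=C1C(C(O[Si](C)(C)C(C)(C)C)=C(C)C)=C(OC)C=C(OCC)C1(C)C | intermediate
17 | 3,5-dihydroxy-6,6-dimethyl-2-(2-methylpropanoyl)cyclohexa-2,4-dien-1-one (isobutyrylfilicinic acid) | CC(C)C(=O)C1=C(O)C=C(O)C(C)(C)C1=O | intermediate
18 | phenyl(2,4,6-trihydroxyphenyl)methanone (2,4,6-trihydroxybenzophenone) | O=C(c1ccccc1)c1c(O)cc(O)cc1O | starting material
19 | (2,6-dihydroxy-4-{[tri(propan-2-yl)silyl]oxy}phenyl)(phenyl)methanone | O=C(c1ccccc1)c1c(O)cc(O[Si](C(C)C)(C(C)C)C(C)C)cc1O | intermediate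
20 | {2-hydroxy-6-[(3-methylbut-2-en-1-yl)oxy]-4-{[tri(propan-2-yl)silyl]oxy}phenyl}(phenyl)methanone | CC(C)=CCOc1cc(O[Si](C(C)C)(C(C)C)C(C)C)cc(O)c1C(=O)c1ccccc1 | intermediate
21 | {3-[(dimethylamino)methyl]-2-hydroxy-6-[(3-methylbut-2-en-1-yl)oxy]-4-{[tri(propan-2-yl)silyl]oxy}phenyl}(phenyl)methanone | CC(C)=CCOc1cc(O[Si](C(C)C)(C(C)C)C(C)C)c(CN(C)C)c(O)c1C(=O)c1ccccc1 | intermediate
22 | 2-benzoyl-6-methylidene-3-[(3-methylbut-2-en-1-yl)oxy]-5-{[tri(propan-2-yl)silyl]oxy}cyclohexa-2,4-dien-1-one | C=C1C(=O)C(C(=O)c2ccccc2)=C(OCC=C(C)C)C=C1O[Si](C(C)C)(C(C)C)C(C)C | intermediate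
23 | 4-({3-benzoyl-2-hydroxy-4-[(3-methylbut-2-en-1-yl)oxy]-6-{[tri(propan-2-yl)silyl]oxy}phenyl}methyl)-3,5-dihydroxy-6,6-dimethyl-2-(2-methylpropanoyl)cyclohexa-2,4-dien-1-one | CC(C)=CCOc1cc(O[Si](C(C)C)(C(C)C)C(C)C)c(CC2=C(O)C(C)(C)C(=O)C(C(=O)C(C)C)=C2O)c(O)c1C(=O)c1ccccc1 | intermediate
24 | 4-({3-benzoyl-2,6-dihydroxy-4-[(3-methylbut-2-en-1-yl)oxy]phenyl}methyl)-3,5-dihydroxy-6,6-dimethyl-2-(2-methylpropanoyl)cyclohexa-2,4-dien-1-one (sarothralin) | CC(C)=CCOc1cc(O)c(CC2=C(O)C(C)(C)C(=O)C(C(=O)C(C)C)=C2O)c(O)c1C(=O)c1ccccc1 | target

**Step count and risks**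

Total steps: 10. Longest linear sequence: 6 (steps 2, 3, 4, 5, 9, 10); the aromatic branch (steps 6, 7, 8) joins at step 9.

Step 4 (proposed new method). The first electrocyclic opening of the vinylogous-ester cyclobutenone may be too slow below the temperature at which the vinylketene drains away by 1,5-hydrogen shift from its inward methyl group or the ynol ether oligomerizes, so that the cycloaddition never competes. The fallback uses known chemistry and sets out from 2. Friedel–Crafts acylation of phloroglucinol with 2 (AlCl3, nitrobenzene, 65 °C) should give 2-methyl-1-(2,4,6-trihydroxyphenyl)propan-1-one F1. Dearomatizing geminal C-methylation (MeI, NaOMe, MeOH, rt) passes through the monomethyl compound 2-methyl-1-(2,4,6-trihydroxy-3-methylphenyl)propan-1-one F2 and should give isobutyrylfilicinic acid, so the route is rejoined at 17.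

Step 3. Conjugate addition of the amine to the silyl-activated ynone, or polymerization of this sensitive push–pull alkyne, may outrun deprotonation at the hindered methine. The fallback makes the enolate by carbon–carbon bond formation instead of enolization and sets out from 5 and 2. Lithium methoxyethynide 9 is generated from 5 as in step 2 and freed of diisopropylamine in vacuo. It is added at −78 °C in THF to a salt-free ether solution of dimethylketene 3 (from 2 and Et3N, filtered), with one extra equivalent of 3 sacrificed to the lithium methoxide present. This should give lithium 1-methoxy-4-methylpent-3-en-1-yn-3-olate F3, and O-silylation with TBSCl rejoins the route at 12.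

Step 8. The iminium ion may attack the other open ring carbon (para to the free hydroxyl), or substitution next to the bulky silyl ether may stall, giving regioisomer mixtures or no conversion. The fallback sets out from 20 and uses a formylation that is delivered through the magnesium phenoxide and can only go ortho to the free hydroxyl (MgCl2, Et3N, paraformaldehyde, MeCN, reflux). It should give 3-benzoyl-2-hydroxy-4-[(3-methylbut-2-en-1-yl)oxy]-6-{[tri(propan-2-yl)silyl]oxy}benzaldehyde F4. NaBH4 (EtOH, 0 °C) should reduce the aldehyde, but not the hindered chelated diaryl ketone, to the benzylic alcohol {2-hydroxy-3-(hydroxymethyl)-6-[(3-methylbut-2-en-1-yl)oxy]-4-{[tri(propan-2-yl)silyl]oxy}phenyl}(phenyl)methanone F5. Heating F5 with 17 in 1,4-dioxane at 90 °C loses water to the same ortho-quinone methide 22 and rejoins the route at 23.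

Further compounds
F1 | step 4 | 2-methyl-1-(2,4,6-trihydroxyphenyl)propan-1-one | CC(C)C(=O)c1c(O)cc(O)cc1O
F2 | step 4 | 2-methyl-1-(2,4,6-trihydroxy-3-methylphenyl)propan-1-one | CC(C)C(=O)c1c(O)cc(O)c(C)c1O
F3 | step 3 | lithium 1-methoxy-4-methylpent-3-en-1-yn-3-olate | COC#CC([O-])=C(C)C.[Li+]
F4 | step 8 | 3-benzoyl-2-hydroxy-4-[(3-methylbut-2-en-1-yl)oxy]-6-{[tri(propan-2-yl)silyl]oxy}benzaldehyde | CC(C)=CCOc1cc(O[Si](C(C)C)(C(C)C)C(C)C)c(C=O)c(O)c1C(=O)c1ccccc1
F5 | step 8 | {2-hydroxy-3-(hydroxymethyl)-6-[(3-methylbut-2-en-1-yl)oxy]-4-{[tri(propan-2-yl)silyl]oxy}phenyl}(phenyl)methanone | CC(C)=CCOc1cc(O[Si](C(C)C)(C(C)C)C(C)C)c(CO)c(O)c1C(=O)c1ccccc1
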